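**Retrosynthetic overview**
1. Lychnophorolide B ⇒ C15 desilylation and C8 tigloylation of macrocyclic alcohol 23.
2. 23 ⇒ C7–C8 bond by intramolecular chromium Barbier allylation of aldehyde/bromomethyl-butenolide 21 (10-membered carbocycle, formed last).
3. Butenolide ⇒ ring-closing metathesis of acrylate 19 (lactone ring, formed second); furanone of 19 ⇒ gold-triggered 5-endo cyclization with 1,2-shift of the C14 methyl from C1 to C10 in α-hydroxy ketone 17 (furanone ring, formed first; sets C10).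
4. 17 ⇒ esterification and Sonogashira coupling (C3–C4) of vinyl iodide 7 with alkynyl α-hydroxy ketone 13.
5. 7 ⇒ propargyl alcohol + acrolein (asymmetric alkynylation, directed hydroalumination/iodination); 13 ⇒ methyl pyruvate + ethynyltrimethylsilane (asymmetric alkynylation) + acetal Grignard 12.

Assumption: the SMILES is read as the (E)-ester (tiglate) with (4Z,6R,7R,8S,10R) configuration, germacranolide numbering C1–C15 is used for all intermediates, and each named ligand enantiomer is taken to be the one that gives the drawn configuration (otherwise its mirror image is used).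

**Route**

Step 1
Reactants: 1 prop-2-yn-1-ol
Product: 2 tert-butyldimethyl(prop-2-yn-1-yloxy)silane
Conditions: TBSCl, imidazole, CH2Cl2, 0 °C to rt
Reagents that add atoms: tert-butyldimethylsilyl chloride, CC(C)(C)[Si](C)(C)Cl
Why: Standard silyl ether protection of the only hydroxyl (future C15–O); no stereocentre is formed.

Step 2
Reactants: 2 tert-butyldimethyl(prop-2-yn-1-yloxy)silane; 3 prop-2-enal (acrolein)
Product: 5 (S)-6-(tert-butyldimethylsilyloxy)hex-1-en-4-yn-3-ol, via methylzinc acetylide 4 (not isolated)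
Conditions: 2 (2.8 equiv), Me2Zn (3 equiv), (R,R)-ProPhenol (20 mol%), Ph3PO (40 mol%), toluene, 0 °C, 1 h; then 3 added over 4 h, 4 °C
Reagents that add atoms: none
Why: Zinc–ProPhenol catalysed enantioselective alkynylation of an enal, in which acetylide 4 adds to acrolein inside the chiral dinuclear zinc pocket and sets the C6 carbinol as (S) by catalyst control, slow aldehyde addition suppressing the racemic background reaction.

Step 3
Reactants: 5 (S)-6-(tert-butyldimethylsilyloxy)hex-1-en-4-yn-3-ol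
Product: 7 (S,Z)-6-(tert-butyldimethylsilyloxy)-5-iodohexa-1,4-dien-3-ol, via cyclic alkenylaluminate 6 (not isolated)
Conditions: NaAlH2(OCH2CH2OMe)2 (Red-Al, 1.6 equiv), THF, 0 °C to rt; then I2, −78 °C to 0 °C
Reagents that add atoms: iodine, II
Why: Hydroxyl-directed trans-hydroalumination of the propargylic alcohol puts aluminium on the distal carbon C4 (aluminate 6), and iodinolysis with retention gives the vinyl iodide with iodine cis to C6, which fixes the C4=C5 geometry of the target; C6 is untouched.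

Step 4
Reactants: 8 methyl 2-oxopropanoate (methyl pyruvate); 9 ethynyltrimethylsilane
Product: 10 methyl (R)-2-hydroxy-2-methyl-4-(trimethylsilyl)but-3-ynoate
Conditions: Zn(OTf)2 (20 mol%), (1S,2S)-2-(dimethylamino)-3-(tert-butyldimethylsilyloxy)-1-(4-nitrophenyl)propan-1-ol (22 mol%), Et3N (30 mol%), toluene, 70 °C, sealed tube
Reagents that add atoms: none
Why: Zinc triflate/amino alcohol catalysed enantioselective alkynylation of an α-keto ester, in which the zinc acetylide adds to one face of the chelated ketone and sets the tertiary carbinol (R) that later becomes C1.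

Step 5
Reactants: 10 methyl (R)-2-hydroxy-2-methyl-4-(trimethylsilyl)but-3-ynoate
Product: 11 (R)-2-hydroxy-N-methoxy-N,2-dimethyl-4-(trimethylsilyl)but-3-ynamide
Conditions: MeNH(OMe)·HCl (2.5 equiv), iPrMgCl (6 equiv), THF, −20 °C to 0 °C
Reagents that add atoms: N,O-dimethylhydroxylamine hydrochloride, CNOC.Cl
Why: Direct aminolysis of the ester by the magnesium amide of N,O-dimethylhydroxylamine (Weinreb amide formation); the quaternary carbinol cannot epimerise.

Step 6
Reactants: 11 (R)-2-hydroxy-N-methoxy-N,2-dimethyl-4-(trimethylsilyl)but-3-ynamide; 12 (1,3-dioxolan-2-ylmethyl)magnesium bromide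
Product: 13 (R)-1-(1,3-dioxolan-2-yl)-3-hydroxy-3-methyl-5-(trimethylsilyl)pent-4-yn-2-one
Conditions: 12 (0.5 M in THF, 3 equiv), THF, 0 °C to rt; aq NH4Cl
Reagents that add atoms: none
Why: Weinreb ketone synthesis, the Grignard adding once to the N-methoxy-N-methylamide to give the C10 ketone with C9 and the masked C8 aldehyde; the carbinol centre is untouched.

Step 7
Reactants: 7 (S,Z)-6-(tert-butyldimethylsilyloxy)-5-iodohexa-1,4-dien-3-ol; 13 (R)-1-(1,3-dioxolan-2-yl)-3-hydroxy-3-methyl-5-(trimethylsilyl)pent-4-yn-2-one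
Product: 15 (3R,6E,8S)-6-[(tert-butyldimethylsilyloxy)methyl]-1-(1,3-dioxolan-2-yl)-3,8-dihydroxy-3-methyldeca-6,9-dien-4-yn-2-one, via terminal alkyne 14 (not isolated)
Conditions: Pd(PPh3)4 (5 mol%), CuI (10 mol%), CsF (2.5 equiv), THF/MeOH (4:1), rt, degassed
Reagents that add atoms: none
Why: One-pot fluoride-triggered protodesilylation and Sonogashira coupling forms the C3–C4 bond with retention of the vinyl iodide geometry; neither stereocentre takes part.

Step 8
Reactants: 15 (3R,6E,8S)-6-[(tert-butyldimethylsilyloxy)methyl]-1-(1,3-dioxolan-2-yl)-3,8-dihydroxy-3-methyldeca-6,9-dien-4-yn-2-one; 16 2-(bromomethyl)acrylic acid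
Product: 17 (3S,4E,8R)-5-[(tert-butyldimethylsilyloxy)methyl]-10-(1,3-dioxolan-2-yl)-8-hydroxy-8-methyl-9-oxodeca-1,4-dien-6-yn-3-yl 2-(bromomethyl)acrylate
Conditions: DCC (1.3 equiv), DMAP (5 mol%), CH2Cl2, −20 °C to 0 °C
Reagents that add atoms: none
Why: Steglich esterification of the secondary bis-allylic hydroxyl with retention at C6 (the tertiary propargylic hydroxyl is too hindered), which also masks the hydroxyl that would otherwise cyclise onto the alkyne in step 9.

Step 9
Reactants: 17 (3S,4E,8R)-5-[(tert-butyldimethylsilyloxy)methyl]-10-(1,3-dioxolan-2-yl)-8-hydroxy-8-methyl-9-oxodeca-1,4-dien-6-yn-3-yl 2-(bromomethyl)acrylate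
Product: 19 (3S,4Z)-6-(tert-butyldimethylsilyloxy)-5-[(5R)-5-(1,3-dioxolan-2-ylmethyl)-5-methyl-4-oxo-4,5-dihydrofuran-2-yl]hexa-1,4-dien-3-yl 2-(bromomethyl)acrylate, via aurated oxocarbenium 18 (not isolated)
Conditions: AuCl3 (5 mol%), CH2Cl2, 0 °C to rt, dark
Reagents that add atoms: none
Why: Proposed new method: trivalent gold activates the alkyne, the C10 ketone oxygen closes 5-endo-dig onto the alkenyl-substituted carbon C3 to give oxocarbenium 18, and the C14 methyl then migrates suprafacially from C1 to the cationic C10 (α-ketol-type 1,2-shift driven by formation of the C1 ketone) before protodeauration, so the (R)-carbinol is relayed to the new quaternary (10R) centre as the furanone ring forms; the closest known reaction is the gold- or platinum-catalysed heterocyclization/1,2-migration of simple racemic 2-hydroxy-2-alkynyl ketones to 3(2H)-furanones, not yet shown as a stereo-relaying step or on an alkenyl-alkyne carrying an allylic ester and an allylic bromide.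

Step 10
Reactants: 19 (3S,4Z)-6-(tert-butyldimethylsilyloxy)-5-[(5R)-5-(1,3-dioxolan-2-ylmethyl)-5-methyl-4-oxo-4,5-dihydrofuran-2-yl]hexa-1,4-dien-3-yl 2-(bromomethyl)acrylate
Product: 20 (5R)-3-(bromomethyl)-5-{(1Z)-3-(tert-butyldimethylsilyloxy)-2-[(5R)-5-(1,3-dioxolan-2-ylmethyl)-5-methyl-4-oxo-4,5-dihydrofuran-2-yl]prop-1-en-1-yl}furan-2(5H)-one
Conditions: second-generation Hoveyda–Grubbs catalyst (10 mol%), toluene (5 mM), 80 °C, argon sparge
Reagents that add atoms: none
Why: Ring-closing metathesis between the vinyl group and the 2-substituted acrylate forms the trisubstituted butenolide with loss of ethene and leaves the allylic bromide in place; C6 and C10 are not involved.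

Step 11
Reactants: 20 (5R)-3-(bromomethyl)-5-{(1Z)-3-(tert-butyldimethylsilyloxy)-2-[(5R)-5-(1,3-dioxolan-2-ylmethyl)-5-methyl-4-oxo-4,5-dihydrofuran-2-yl]prop-1-en-1-yl}furan-2(5H)-one
Product: 21 2-[(2R)-5-{(1Z)-1-[(2R)-4-(bromomethyl)-5-oxo-2,5-dihydrofuran-2-yl]-3-(tert-butyldimethylsilyloxy)prop-1-en-2-yl}-2-methyl-3-oxo-2,3-dihydrofuran-2-yl]acetaldehyde
Conditions: In(OTf)3 (5 mol%), acetone/H2O (20:1), rt; used crude
Reagents that add atoms: water, O
Why: Mild Lewis-acid catalysed acetal hydrolysis unmasks the C8 aldehyde under nearly neutral conditions that spare the silyl ether, the allylic bromide and the elimination-prone β-alkoxy aldehyde.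

Step 12
Reactants: 21 2-[(2R)-5-{(1Z)-1-[(2R)-4-(bromomethyl)-5-oxo-2,5-dihydrofuran-2-yl]-3-(tert-butyldimethylsilyloxy)prop-1-en-2-yl}-2-methyl-3-oxo-2,3-dihydrofuran-2-yl]acetaldehyde
Product: 23 (4Z,6R,7R,8S,10R)-15-(tert-butyldimethylsilyloxy)-8-hydroxy-1-oxo-3,10-epoxygermacra-2,4,11(13)-trien-12,6-olide, via allylchromium dichloride 22 (not isolated)
Conditions: CrCl2 (10 equiv), THF/DMF (4:1), rt, 21 added over 10 h (final 1 mM)
Reagents that add atoms: none
Why: Intramolecular chromium-mediated Barbier (Nozaki–Hiyama) allylation, in which allylchromium 22 attacks the aldehyde through its γ-carbon C7 in a chair transition state, anti to the C6 substituent (trans-lactone, 7R) and, with the allyl geometry fixed by the butenolide ring, with the anti C7/C8 relationship (8S), closing the 10-membered ring under high dilution.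

Step 13
Reactants: 23 (4Z,6R,7R,8S,10R)-15-(tert-butyldimethylsilyloxy)-8-hydroxy-1-oxo-3,10-epoxygermacra-2,4,11(13)-trien-12,6-olide; 24 (E)-2-methylbut-2-enoyl chloride (tigloyl chloride)
Product: 25 (4Z,6R,7R,8S,10R)-15-(tert-butyldimethylsilyloxy)-1-oxo-3,10-epoxygermacra-2,4,11(13)-trien-12,6-olid-8-yl (E)-2-methylbut-2-enoate
Conditions: 24 (3 equiv), pyridine, DMAP (20 mol%), CH2Cl2, 0 °C to rt
Reagents that add atoms: none
Why: DMAP-catalysed acylation of the secondary C8 hydroxyl with retention at C8; the (E)-ester is the thermodynamically stable geometry.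

Step 14
Reactants: 25 (4Z,6R,7R,8S,10R)-15-(tert-butyldimethylsilyloxy)-1-oxo-3,10-epoxygermacra-2,4,11(13)-trien-12,6-olid-8-yl (E)-2-methylbut-2-enoate
Product: 26 Lychnophorolide B
Conditions: HF·pyridine, THF/pyridine, 0 °C to rt
Reagents that add atoms: none
Why: Fluoride-mediated cleavage of the primary allylic silyl ether under buffered conditions that leave the α-methylene lactone, the tiglate and the furanone intact.

**Compound list**
1 | prop-2-yn-1-ol | C#CCO | starting material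
2 | tert-butyldimethyl(prop-2-yn-1-yloxy)silane | C#CCO[Si](C)(C)C(C)(C)C | intermediate
3 | prop-2-enal (acrolein) | C=CC=O | starting material
4 | [3-(tert-butyldimethylsilyloxy)prop-1-yn-1-yl](methyl)zinc, not isolated | C[Zn]C#CCO[Si](C)(C)C(C)(C)C | intermediate
5 | (S)-6-(tert-butyldimethylsilyloxy)hex-1-en-4-yn-3-ol | C=C[C@H](O)C#CCO[Si](C)(C)C(C)(C)C | intermediate
6 | sodium (S)-2,2-bis(2-methoxyethoxy)-3-[(tert-butyldimethylsilyloxy)methyl]-5-vinyl-2,5-dihydro-1,2-oxaluminol-2-uide, not isolated | [Na+].C=C[C@H]1C=C(CO[Si](C)(C)C(C)(C)C)[Al-](OCCOC)(OCCOC)O1 | intermediate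
7 | (S,Z)-6-(tert-butyldimethylsilyloxy)-5-iodohexa-1,4-dien-3-ol | C=C[C@H](O)/C=C(\I)CO[Si](C)(C)C(C)(C)C | intermediate
8 | methyl 2-oxopropanoate (methyl pyruvate) | CC(=O)C(=O)OC | starting material
9 | ethynyltrimethylsilane | C#C[Si](C)(C)C | starting material
10 | methyl (R)-2-hydroxy-2-methyl-4-(trimethylsilyl)but-3-ynoate | C[Si](C)(C)C#C[C@@](C)(O)C(=O)OC | intermediate
11 | (R)-2-hydroxy-N-methoxy-N,2-dimethyl-4-(trimethylsilyl)but-3-ynamide | C[Si](C)(C)C#C[C@@](C)(O)C(=O)N(C)OC | intermediate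
12 | (1,3-dioxolan-2-ylmethyl)magnesium bromide | Br[Mg]CC1OCCO1 | starting material
13 | (R)-1-(1,3-dioxolan-2-yl)-3-hydroxy-3-methyl-5-(trimethylsilyl)pent-4-yn-2-one | C[Si](C)(C)C#C[C@@](C)(O)C(=O)CC1OCCO1 | intermediate
14 | (R)-1-(1,3-dioxolan-2-yl)-3-hydroxy-3-methylpent-4-yn-2-one, not isolated | C#C[C@@](C)(O)C(=O)CC1OCCO1 | intermediate
15 | (3R,6E,8S)-6-[(tert-butyldimethylsilyloxy)methyl]-1-(1,3-dioxolan-2-yl)-3,8-dihydroxy-3-methyldeca-6,9-dien-4-yn-2-one | C=C[C@H](O)/C=C(/CO[Si](C)(C)C(C)(C)C)C#C[C@@](C)(O)C(=O)CC1OCCO1 | intermediate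
16 | 2-(bromomethyl)acrylic acid | C=C(CBr)C(=O)O | starting material
17 | (3S,4E,8R)-5-[(tert-butyldimethylsilyloxy)methyl]-10-(1,3-dioxolan-2-yl)-8-hydroxy-8-methyl-9-oxodeca-1,4-dien-6-yn-3-yl 2-(bromomethyl)acrylate | C=C[C@H](OC(=O)C(=C)CBr)/C=C(/CO[Si](C)(C)C(C)(C)C)C#C[C@@](C)(O)C(=O)CC1OCCO1 | intermediate
18 | zwitterion, not isolated: 3H-furan-1-ium with C2 bearing the (1,3-dioxolan-2-yl)methyl group, C3 (3S, same spatial arrangement as in 17) bearing OH and CH3, C4 bearing AuCl3(−), C5 bearing the (2Z,4S)-4-[2-(bromomethyl)acryloyloxy]-1-(tert-butyldimethylsilyloxy)hexa-2,5-dien-2-yl group | C=C[C@H](OC(=O)C(=C)CBr)/C=C(/CO[Si](C)(C)C(C)(C)C)C1=C([Au-](Cl)(Cl)Cl)[C@@](C)(O)C(CC2OCCO2)=[O+]1 | intermediate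
19 | (3S,4Z)-6-(tert-butyldimethylsilyloxy)-5-[(5R)-5-(1,3-dioxolan-2-ylmethyl)-5-methyl-4-oxo-4,5-dihydrofuran-2-yl]hexa-1,4-dien-3-yl 2-(bromomethyl)acrylate | C=C[C@H](OC(=O)C(=C)CBr)/C=C(/CO[Si](C)(C)C(C)(C)C)C1=CC(=O)[C@@](C)(CC2OCCO2)O1 | intermediate
20 | (5R)-3-(bromomethyl)-5-{(1Z)-3-(tert-butyldimethylsilyloxy)-2-[(5R)-5-(1,3-dioxolan-2-ylmethyl)-5-methyl-4-oxo-4,5-dihydrofuran-2-yl]prop-1-en-1-yl}furan-2(5H)-one | BrCC1=C[C@@H](/C=C(/CO[Si](C)(C)C(C)(C)C)C2=CC(=O)[C@@](C)(CC3OCCO3)O2)OC1=O | intermediate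
21 | 2-[(2R)-5-{(1Z)-1-[(2R)-4-(bromomethyl)-5-oxo-2,5-dihydrofuran-2-yl]-3-(tert-butyldimethylsilyloxy)prop-1-en-2-yl}-2-methyl-3-oxo-2,3-dihydrofuran-2-yl]acetaldehyde | BrCC1=C[C@@H](/C=C(/CO[Si](C)(C)C(C)(C)C)C2=CC(=O)[C@@](C)(CC=O)O2)OC1=O | intermediate
22 | dichloro{[(5R)-5-{(1Z)-3-(tert-butyldimethylsilyloxy)-2-[(5R)-5-methyl-4-oxo-5-(2-oxoethyl)-4,5-dihydrofuran-2-yl]prop-1-en-1-yl}-2-oxo-2,5-dihydrofuran-3-yl]methyl}chromium, not isolated | Cl[Cr](Cl)CC1=C[C@@H](/C=C(/CO[Si](C)(C)C(C)(C)C)C2=CC(=O)[C@@](C)(CC=O)O2)OC1=O | intermediate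
23 | (4Z,6R,7R,8S,10R)-15-(tert-butyldimethylsilyloxy)-8-hydroxy-1-oxo-3,10-epoxygermacra-2,4,11(13)-trien-12,6-olide | C=C1C(=O)O[C@@H]2/C=C(/CO[Si](C)(C)C(C)(C)C)C3=CC(=O)[C@@](C)(C[C@H](O)[C@@H]12)O3 | intermediate
24 | (E)-2-methylbut-2-enoyl chloride (tigloyl chloride) | C/C=C(\C)C(=O)Cl | starting material
25 | (4Z,6R,7R,8S,10R)-15-(tert-butyldimethylsilyloxy)-1-oxo-3,10-epoxygermacra-2,4,11(13)-trien-12,6-olid-8-yl (E)-2-methylbut-2-enoate | C=C1C(=O)O[C@@H]2/C=C(/CO[Si](C)(C)C(C)(C)C)C3=CC(=O)[C@@](C)(C[C@H](OC(=O)/C(C)=C/C)[C@@H]12)O3 | intermediate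
26 | Lychnophorolide B, (4Z,6R,7R,8S,10R)-15-hydroxy-1-oxo-3,10-epoxygermacra-2,4,11(13)-trien-12,6-olid-8-yl (E)-2-methylbut-2-enoate | C=C1C(=O)O[C@@H]2/C=C(/CO)C3=CC(=O)[C@@](C)(C[C@H](OC(=O)/C(C)=C/C)[C@@H]12)O3 | target

**Step count and risks**
Total: 14 steps. Longest linear sequence: 11 steps (steps 1–3 then 7–14; the branch through steps 4–6 is equally long).

Three steps most likely to fail:

Step 9, the new gold-triggered cyclization with 1,2-methyl shift. The risks are ionisation of the bis-allylic ester by the Lewis-acidic gold salt, a competing Meyer–Schuster pathway, and incomplete relay of configuration. The fallback uses known chemistry without a shift: it sets out from Weinreb amide 11 and vinyl iodide 7 and comes back at furanone 19. The carbinol of 11 is used directly as C10, its alkyne becoming the C9–C8 arm and its amide carbon becoming C1 (the (R) configuration maps onto 10R). K2CO3 in MeOH removes the silyl group to give (R)-2-hydroxy-N-methoxy-N,2-dimethylbut-3-ynamide F1. Anti-Markovnikov hydroboration–oxidation of the terminal alkyne (dicyclohexylborane, then NaBO3) gives (R)-2-hydroxy-N-methoxy-N,2-dimethyl-4-oxobutanamide F2, which is protected with ethylene glycol and PPTS as (R)-3-(1,3-dioxolan-2-yl)-2-hydroxy-N-methoxy-N,2-dimethylpropanamide F3. Stille coupling of 7 with tributyl(ethynyl)stannane (Pd(PPh3)4, DMF) gives (S,E)-5-[(tert-butyldimethylsilyloxy)methyl]hepta-1,4-dien-6-yn-3-ol F4. Its dilithio derivative (n-BuLi, 2 equiv) adds to the magnesium alkoxide of F3 to give the α'-hydroxy ynone (2R,6E,8S)-6-[(tert-butyldimethylsilyloxy)methyl]-1-(1,3-dioxolan-2-yl)-2,8-dihydroxy-2-methyldeca-6,9-dien-4-yn-3-one F5. Steglich esterification with 16 gives (3S,4E,9R)-5-[(tert-butyldimethylsilyloxy)methyl]-10-(1,3-dioxolan-2-yl)-9-hydroxy-9-methyl-8-oxodeca-1,4-dien-6-yn-3-yl 2-(bromomethyl)acrylate F6. The established 5-endo-dig cyclization of α'-hydroxy ynones to 3(2H)-furanones (Ph3PAuNTf2, 2 mol%, monovalent gold, toluene, rt) then gives 19.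

Step 12, the chromium Barbier macrocyclization. The ring closure has precedent for this ring type, so the main risk is the wrong C8 configuration from an open or boat transition state. The fallback sets out from aldehyde 21 and comes back at ester 25. If the closure gives the epimer (4Z,6R,7R,8R,10R)-15-(tert-butyldimethylsilyloxy)-8-hydroxy-1-oxo-3,10-epoxygermacra-2,4,11(13)-trien-12,6-olide F7, the esterification is changed instead of the ring closure: Mitsunobu reaction of F7 with (E)-2-methylbut-2-enoic acid (PPh3, DIAD, toluene, 0 °C) inverts C8 and gives 25 directly, bypassing 23 and step 13.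

Step 2, the asymmetric alkynylation of acrolein. Acrolein polymerises easily and is the smallest enal for this catalyst, so yield and ee are uncertain. The fallback sets out from 2 and 3 and comes back at 5. The lithium acetylide of 2 (n-BuLi, THF, −78 °C) adds to acrolein to give racemic 6-(tert-butyldimethylsilyloxy)hex-1-en-4-yn-3-ol F8. Lipase-catalysed kinetic resolution (Candida antarctica lipase B, vinyl acetate, hexane, rt) acetylates the (R)-enantiomer to (R)-6-(tert-butyldimethylsilyloxy)hex-1-en-4-yn-3-yl acetate F9 and leaves (S)-alcohol 5 (at most 50%), separated by chromatography.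

**Further compounds**
F1 | step 9 | (R)-2-hydroxy-N-methoxy-N,2-dimethylbut-3-ynamide | C#C[C@@](C)(O)C(=O)N(C)OC
F2 | step 9 | (R)-2-hydroxy-N-methoxy-N,2-dimethyl-4-oxobutanamide | O=CC[C@@](C)(O)C(=O)N(C)OC
F3 | step 9 | (R)-3-(1,3-dioxolan-2-yl)-2-hydroxy-N-methoxy-N,2-dimethylpropanamide | O1CCOC1C[C@@](C)(O)C(=O)N(C)OC
F4 | step 9 | (S,E)-5-[(tert-butyldimethylsilyloxy)methyl]hepta-1,4-dien-6-yn-3-ol | C=C[C@H](O)/C=C(/CO[Si](C)(C)C(C)(C)C)C#C
F5 | step 9 | (2R,6E,8S)-6-[(tert-butyldimethylsilyloxy)methyl]-1-(1,3-dioxolan-2-yl)-2,8-dihydroxy-2-methyldeca-6,9-dien-4-yn-3-one | C=C[C@H](O)/C=C(/CO[Si](C)(C)C(C)(C)C)C#CC(=O)[C@](C)(O)CC1OCCO1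
F6 | step 9 | (3S,4E,9R)-5-[(tert-butyldimethylsilyloxy)methyl]-10-(1,3-dioxolan-2-yl)-9-hydroxy-9-methyl-8-oxodeca-1,4-dien-6-yn-3-yl 2-(bromomethyl)acrylate | C=C[C@H](OC(=O)C(=C)CBr)/C=C(/CO[Si](C)(C)C(C)(C)C)C#CC(=O)[C@](C)(O)CC1OCCO1
F7 | step 12 | (4Z,6R,7R,8R,10R)-15-(tert-butyldimethylsilyloxy)-8-hydroxy-1-oxo-3,10-epoxygermacra-2,4,11(13)-trien-12,6-olide | C=C1C(=O)O[C@@H]2/C=C(/CO[Si](C)(C)C(C)(C)C)C3=CC(=O)[C@@](C)(C[C@@H](O)[C@@H]12)O3
F8 | step 2 | racemic 6-(tert-butyldimethylsilyloxy)hex-1-en-4-yn-3-ol | C=CC(O)C#CCO[Si](C)(C)C(C)(C)C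
F9 | step 2 | (R)-6-(tert-butyldimethylsilyloxy)hex-1-en-4-yn-3-yl acetate | C=C[C@@H](OC(C)=O)C#CCO[Si](C)(C)C(C)(C)C
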